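**Slow clock.** Slowness is the first worry: is a flask still reacting at the end?

the same everywhere: J 0.050 M
- birch: X 0.083 equiv; Z 5 equiv; run made earlier
- larch: X 1 equiv; Z 5 equiv; run made earlier
- Tuesday's: X 0.150 equiv; Z 5.00 equiv; time 50 min
- Friday's: X 0.300 equiv; Z 5.00 equiv; time 50 min
- Wednesday's: X 0.600 equiv; Z 5.00 equiv; time 50 min
- Saturday's: X 1.20 equiv; Z 5.00 equiv; time 50 min

| run | time / min | L / % | J / % |
|---|---|---|---|
| birch | 2.00 | 1 | 99 |
| birch | 5.00 | 2 | 96 |
| birch | 10.0 | 4 | 96 |
| birch | 25.0 | 7 | 93 |
| larch | 2.00 | 5 | 88 |
| larch | 5.00 | 12 | 74 |
| larch | 10.0 | 15 | 63 |
| larch | 25.0 | 14 | 51 |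

(standard deviation of a reading: 1.5 percentage points)

- "hardly changes" means that all values lie within two and a half points (for a concentration: within two and a half percent of the largest)

- amount of L at the end, in percent of the J charged for Tuesday's, Friday's, Wednesday's, Saturday's, in this order
- the course of these numbers from the first flask to the last (falls all the way / rises, then falls / falls, then rises / rises all the way / hardly changes)

In larch, J falls to 88% by 2.00 min, a loss rate of 0.0639 min⁻¹ with X and J equal. In Tuesday's flask J far outnumbers X, so by the step on J alone I estimate that X decays pseudo-first-order at about that rate, with a half-life of 10.8 min, shorter than the 50 min allowed. You may therefore reckon Tuesday's as if its X were consumed. Saturday's flask is the objection, since this clock does not apply at 1.20 equiv; I assume the same there, unproved.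

**The rule.** J and L compete for X. At the top of L, L is made as fast as it is lost, and X cancels if both steps are first order in it. So J over L at the top reads the selectivity factor s, the rate constant for L's loss over that for J's. Larch has its highest reading of L at 10.0 min, which gives s = 4.20. The objection is that the top may lie between readings: the ratio at 25.0 min is 3.64, and the scatter of L alone moves it by 0.420. I carry the first value as a reading.

**Small correction.** In Tuesday's flask, one L per X gives 15.0% as the uncorrected figure. But L competes, so L falls short of J lost by s/2 times the square of J lost, all as fractions of the charge. X spent is J lost plus J lost minus L, because each L lost takes one more X. Solving gives J lost 12.0% and L 8.97%. Friday's flask, reckoned likewise, gives 11.7%.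

**Far side.** The correction grows too large beyond that, so I use the integrated curve of L against J, from which X has dropped out. Its top is L = s to the power −s/(s−1), or 15.2%, reached at 0.571 equivalents of X; Wednesday's flask, at 0.600 equiv, stands near that charge, so I expect about 15.2% of L there. For Saturday's flask, J to the power s is small, so L is J/(s−1), and the balance gives J 34.6% and L 10.8%. The objection is that this balance counts no X taken further on by what L becomes, so I hold this J as a low estimate.

**The forecast.** It gives 12%, 19%, 19% and 10%, a course that rises, then falls, holding that “selectivity to L gets worse as X rises”. My first three figures are lower.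

**The flasks.** They give 9.08%, 12.8%, 14.6% and 10.8%: the course rises, then falls.

    J + X → Z + L (k = 0.0240 M⁻¹ s⁻¹)
    Q + X → Z + E (k = 0.0220 M⁻¹ s⁻¹)
    L + X → G (k = 0.0680 M⁻¹ s⁻¹)
    L + X → Z + Q (k = 0.0380 M⁻¹ s⁻¹)

Wednesday's flask ends with J over L at 4.35, close to s, and it stands beside the turn of the row at 0.57 equiv. Saturday's flask ends at 3.57, below s, so it lies past the top. In Saturday's flask the loss of L + X to G is the largest single effect on the L left at the end: with that step taken away, L ends at 27.2% instead of 10.8%.

The earlier runs and the new flask were computed for substances that don't exist, noise included.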